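Count turnovers before you trust any curve: on the list of suspects free enzyme works on starting material and on target alike, so compare the two times it needs for each in the maple run.

| setting | maple | eta | zeta | epsilon | alpha |
|---|---|---|---|---|---|
| starting material | 0.0050 M | 0.010 M | 0.010 M | 0.010 M | 0.010 M |
| free enzyme | 0.01 mol% | 0.01 mol% | 0.01 mol% | 0.01 mol% | 0.01 mol% |
| added ligand | 3.8 µM | 3.8 µM | 3.8 µM | 3.8 µM | 3.8 µM |
| temperature | 20 °C | 20 °C | 35 °C |  | 5 °C |
| remark | run made earlier |  |  | at 35 °C until 40 s, from then on at 5 °C |  |
| time |  | 3.0 min | 3.0 min | 3.0 min | 3.0 min |

maple run (percent of the starting material charged)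

| time / s | target / % | starting material / % |
|---|---|---|
| 10.0 | 45.7 | 54.4 |
| 15.0 | 59.3 | 39.0 |
| 30.0 | 82.4 | 13.8 |
| 50.0 | 89.0 | 2.9 |

(each reading ± 0.5 percentage points)

- on the list of suspects stand: free enzyme -> unfolded enzyme; starting material + free enzyme -> target + free enzyme; target + free enzyme <-> isomer of the product + free enzyme; free enzyme + added ligand <-> idle complex; starting material + free enzyme -> spent catalyst
- the earlier runs do not show what temperature does; that part of a forecast is a guess
- no earlier run changes the charge of free enzyme; that part of a forecast is a guess

* which flask leads in amount of target, in percent of the starting material charged ("all alike" within 1.5 percentage points) (eta / zeta / epsilon / alpha / all alike)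
* how much target is there at the end, in percent of the starting material charged: eta
* how much target is there at the end, in percent of the starting material charged: zeta
* how much target is there at the end, in percent of the starting material charged: epsilon
* how much target is there at the end, in percent of the starting material charged: alpha

Starting material falls from 54.4% to 2.9% between 10.0 s and 50.0 s, which I read as a rate of 0.0733 s⁻¹, so:

half-life of starting material = 9.46 s

The part of the charge missing from the balance grows from 3.80% at 30.0 s to 8.10% at 50.0 s, a gain of 4.3 percentage points, over a mean target of 85.7%, so:

rate of loss of target = 0.00251 s⁻¹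

half-life of target = 276 s

ratio r = 29.2

This r is the turnover ratio, the turnovers spent on starting material for each one spent on target when the two stand at equal amounts, which is a selectivity factor. Its scatter is about a quarter, since four readings stand behind that gain. As far as both steps go in proportion to free enzyme, the amount of enzyme divides out of r and moves the clock, so for two steps in series I reckon:

peak target = exp(−ln r / (r − 1)) = 88.7%

Past the peak, target falls while free enzyme works, but the step from target to isomer of the product stands on the list of suspects as reversible, so the fall ends at that step's equilibrium. I therefore commit to this peak and to one rule, that the flask leading is the one whose free enzyme stops nearest the end of its starting material; which flask that is remains a guess, because no earlier run shows temperature.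

The forecast names alpha as leader, with 72% there, 45% in eta, 35% in zeta and 58% in epsilon, holding that “conversion should still finish in 3 min while isomerisation stays slow”.

Zeta leads with 88.1%, over 82.7% in epsilon, 63.7% in alpha and 63.2% in eta. At 3.00 min zeta holds 0.294% of its catalyst as free enzyme and 90.4% as unfolded enzyme. Its target stands 0.60 points below the peak reckoned from the ratio of 29.2.

    free enzyme → unfolded enzyme (k = 1.50 × 10⁻⁴ s⁻¹, Ea = 283 kJ mol⁻¹)
    starting material + free enzyme → target + free enzyme, rate k2*[starting material]*[free enzyme]/(1 + ([starting material]/Km2)) (5.84 mM, k = 2.75 × 10⁵ M⁻¹ s⁻¹, Ea = 13.0 kJ mol⁻¹)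
    target + free enzyme ⇌ isomer of the product + free enzyme, rate k3*[free enzyme]*[target] forward; the back reaction follows from the equilibrium constant (K = 0.800, k = 7600 M⁻¹ s⁻¹, Ea = 11.0 kJ mol⁻¹, ΔH = −34.0 kJ mol⁻¹)
    free enzyme + added ligand ⇌ idle complex (K = 1.60 × 10⁵ M⁻¹, k = 29900 M⁻¹ s⁻¹, Ea = 21.0 kJ mol⁻¹, ΔH = −18.0 kJ mol⁻¹)
    starting material + free enzyme → spent catalyst (k = 0.747 M⁻¹ s⁻¹, Ea = 43.0 kJ mol⁻¹)
    (constants at 20 °C)

Take the repeat of eta at 45 °C, which ends with 10.7% target: with so little converted, isomer is about target squared over twice the ratio, 0.0196%. The computed flask holds 0.0413% isomer of the product, twice that.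

The earlier runs and the new flask were generated by integration from invented constants; scatter was added.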